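The vessel is stirred at constant volume, the gas is held, and the free catalyst is charged in mol% of the starting material.

the same everywhere: gas 42 mM (held); free catalyst 5 mol%; second catalyst 0.5 mol% (in portions, 4)

| flask | starting material | remark | time |
|---|---|---|---|
| violet | 0.14 M | run made earlier; portions every 40 s |  |
| teal | 0.22 M | run made earlier; portions every 40 s |  |
| flask | 0.10 M | the portions of second catalyst follow each other after 40 s, the first at the start | 2.5 h |

- violet (time / min: target / %, starting material / %): 8.00: 14.7, 66.4; 25.0: 54.0, 37.3; 40.0: 70.0, 25.5; 60.0: 79.1, 16.6; 90.0: 87.3, 9.2; 120: 91.2, 5.2
- teal (time / min: target / %, starting material / %): 10.0: 24.3, 49.2; 15.0: 38.5, 39.4; 25.0: 60.2, 27.1; 40.0: 77.4, 18.1; 80.0: 88.7, 7.7; 120: 93.0, 2.7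

(standard deviation of a reading: 0.5 percentage points)

- at the start none of the gas is in solution
- a reading or a percentage of target counts all its forms, free or not

* target present at 2.5 h, in percent of the starting material charged
* starting material present at 2.5 h, in percent of the starting material charged
* side product present at 2.5 h, in percent of the starting material charged

Follow one molecule of starting material. At each moment it may meet free catalyst, so its loss is pseudo-first-order, and its survival depends on catalyst concentration times time. Fold this into one number. Take the exposure N, the catalyst charged times the time, scaled by the first violet reading, where little target stands: 5.48 for the flask. With every catalyst molecule working, the survivors are exp(−N), or 0.417%.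

Now test it. Define the working share φ as ln(1/survivors) divided by N. Violet at 120 min has N = 6.14 and φ = 0.481. Teal at 80.0 min has a similar N, 6.43, but φ = 0.398, which is lower. So one number is not enough: concentration acts too.

Extend the line from teal through violet to the flask. This gives φ = 0.523 and 5.69% starting material. Read the late violet gap as the side fork: 3.80% of converted material. My reckoning is then 3.58% side product and 90.7% target.

The forecast says 92.2%, 4.1% and 3.7%, on “inhibition by target, which also scales with concentration”. Its starting material is lower than mine.

The flask gives 91.9% target, 4.51% starting material and 3.30% side product.

    starting material + free catalyst → free catalyst + intermediate (k = 0.122 L mol⁻¹ s⁻¹)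
    coupling partner + second catalyst + intermediate → second catalyst + target (k = 213 L² mol⁻² s⁻¹)
    intermediate → side product (k = 1.19 × 10⁻⁴ s⁻¹)
    free catalyst + target ⇌ idle complex (K = 13.0 L mol⁻¹, k = 0.0730 L mol⁻¹ s⁻¹)
    gas ⇌ coupling partner, rate k5*(csat - [coupling partner]) (kL = 0.00312 s⁻¹)

The working share of the flask comes to 0.565, above my estimate. Free catalyst, target and idle complex (product inhibition) relax by that step alone with a half-life of 0.939 min at the asked time, far shorter than the 2.5 h of the run. Free catalyst reads 50.3% at 1.25 h and 46.3% at 2.50 h. Read at 10 h, the same flask has N = 21.9, free catalyst reads 45.1%, and it holds 0% starting material.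

The numbers in the tables are simulated with made-up constants, and the scatter is random.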